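**Retrosynthetic overview**
- Last bond: C-5' of ring B to the stereocentre, by catalytic asymmetric Friedel–Crafts addition of unprotected cajanin to a vinylogous para-quinone methide; this step sets the only stereocentre and needs no protecting groups.
- Key bond: chromone C-3 to C-1' of ring B. C-3 (the ketone α-carbon, innately nucleophilic) is converted into an electrophilic α-phenyliodonio enone and joined to the equally nucleophilic C-4 of silylated resorcinol.
- The iodonio-chromone comes from the enaminone of 2',6'-dihydroxy-4'-methoxyacetophenone; the quinone methide precursor comes from a chalcone made from 4'-hydroxyacetophenone and 2,4-dimethoxybenzaldehyde.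
- Ring order: rings A and B and the two outer aryl rings are bought; the only ring built is the pyranone (ring C), closed in the key step just before ring B is attached.

The enantiomer of the phosphoric acid is chosen to give the (R)-product; the sense is checked on the first run.

**Step 1**
Reactants: 1 1-(2,6-dihydroxy-4-methoxyphenyl)ethan-1-one; 2 N,N-dimethylformamide dimethyl acetal
Product: 3 (E)-1-(2,6-dihydroxy-4-methoxyphenyl)-3-(dimethylamino)prop-2-en-1-one
Conditions: 2 (1.3 equiv), THF, 60 °C, 3 h
Reagents that add atoms: none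
Why: Enaminone formation: the acetyl CH3 condenses with the amide acetal with loss of two MeOH to give the push–pull (E)-enaminone, and at 60 °C the two carbonyl-flanking phenols are not O-methylated.

**Step 2**
Reactants: 3 (E)-1-(2,6-dihydroxy-4-methoxyphenyl)-3-(dimethylamino)prop-2-en-1-one; 4 [bis(trifluoroacetoxy)iodo]benzene; 5 1,3-bis(trimethylsilyloxy)benzene
Product: 8 cajanin [3-(2,4-dihydroxyphenyl)-5-hydroxy-7-methoxy-4H-chromen-4-one], via chromonyl(phenyl)iodonium trifluoroacetate 6 (not isolated), via bis-silyl cajanin 7 (not isolated)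
Conditions: 4 (1.0 equiv), CH2Cl2, −40 to 0 °C, 30 min; then 5 (2 equiv), (CF3)2CHOH co-solvent (20% v/v), −20 °C to rt; then MeOH, rt, 1 h
Reagents that add atoms: none
Why: Proposed new method: PhI(OCOCF3)2 iodanylates the enamine-like α-carbon of 3 and the liberated CF3CO2H closes the pyranone ring with loss of Me2NH (the trivalent-iodine counterpart of the iodine-triggered enaminone to 3-iodochromone cyclisation), giving 6, an α-phenyliodonio enone whose C-3 is now an electrophilic, enolonium-type carbon; the silylated resorcinol then adds through its C-4 to C-2 of 6, the resulting iodonium ylide is C-protonated to a trans-2-aryl-3-(phenyliodonio)chromanone, and the electron-rich aryl shifts from C-2 to C-3 with loss of PhI and H+ (the phenonium step of the PhI(OH)OTs flavanone to isoflavone rearrangement), so the new C-3–C-1' bond joins two innately nucleophilic carbons; closest known reactions are the enolonium (trivalent-iodine enolate) α-arylation of ketones with electron-rich arenes and the hypervalent-iodine oxidative rearrangement of flavanones.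

**Step 3**
Reactants: 9 1-(4-hydroxyphenyl)ethan-1-one; 10 2,4-dimethoxybenzaldehyde
Product: 11 (E)-3-(2,4-dimethoxyphenyl)-1-(4-hydroxyphenyl)prop-2-en-1-one
Conditions: KOH (50% aq, 6 equiv), EtOH, rt, 48 h; then 1 M HCl to pH 4
Reagents that add atoms: none
Why: Claisen–Schmidt (crossed aldol) condensation: the aldehyde has no α-hydrogens and E1cB dehydration of the aldol gives only the conjugated (E)-enone.

**Step 4**
Reactants: 11 (E)-3-(2,4-dimethoxyphenyl)-1-(4-hydroxyphenyl)prop-2-en-1-one
Product: 12 (E)-3-(2,4-dimethoxyphenyl)-1-(4-hydroxyphenyl)prop-2-en-1-ol (racemic)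
Conditions: iBu2AlH (2.5 equiv), THF, −78 to −40 °C, 1 h; aq potassium sodium tartrate work-up at 0 °C; used the same day
Reagents that add atoms: none
Why: 1,2-Reduction of an enone with iBu2AlH: the first equivalent turns the phenol into its aluminium phenoxide and the second delivers hydride to the carbonyl carbon, not the β-carbon; the carbinol is left racemic because this centre is planarised in step 5.

**Step 5**
Reactants: 8 cajanin (1.2 equiv); 12 (E)-3-(2,4-dimethoxyphenyl)-1-(4-hydroxyphenyl)prop-2-en-1-ol
Product: 14 3-{5-[(1R,2E)-3-(2,4-dimethoxyphenyl)-1-(4-hydroxyphenyl)prop-2-en-1-yl]-2,4-dihydroxyphenyl}-5-hydroxy-7-methoxy-4H-chromen-4-one (caraganin B), via vinylogous para-quinone methide 13 (not isolated)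
Conditions: 3,3'-bis(2,4,6-triisopropylphenyl)-1,1'-binaphthyl-2,2'-diyl hydrogen phosphate (10 mol%, whichever enantiomer delivers the (R)-product), Na2SO4, ClCH2CH2Cl/EtOAc 2:1, −20 °C, 12 added over 4 h
Reagents that add atoms: none
Why: Chiral phosphoric acid-catalysed asymmetric Friedel–Crafts alkylation (1,6-conjugate addition of a phenol to a para-quinone methide formed in situ): the acid dehydrates 12 to 13 and, hydrogen-bonded to both the quinone-methide carbonyl and the 4'-OH of 8, guides C-5' of ring B (ortho to 4'-OH, para to 2'-OH, the only unhindered doubly activated position) onto one enantiotopic face of the methide carbon, which sets the (R)-centre; attack at this carbon and not at the dimethoxyphenyl-bearing terminus keeps the alkene (E) and conjugated with the stronger donor ring.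

**Compound list**
1 | 1-(2,6-dihydroxy-4-methoxyphenyl)ethan-1-one | CC(=O)c1c(O)cc(OC)cc1O | starting material
2 | N,N-dimethylformamide dimethyl acetal | COC(OC)N(C)C | starting material
3 | (E)-1-(2,6-dihydroxy-4-methoxyphenyl)-3-(dimethylamino)prop-2-en-1-one | CN(C)/C=C/C(=O)c1c(O)cc(OC)cc1O | intermediate
4 | [bis(trifluoroacetoxy)iodo]benzene | FC(F)(F)C(=O)OI(OC(=O)C(F)(F)F)c1ccccc1 | starting material
5 | 1,3-bis(trimethylsilyloxy)benzene | C[Si](C)(C)Oc1cccc(O[Si](C)(C)C)c1 | starting material
6 | (5-hydroxy-7-methoxy-4-oxo-4H-chromen-3-yl)(phenyl)iodonium trifluoroacetate | COc1cc(O)c2c(c1)occ([I+]c1ccccc1)c2=O.[O-]C(=O)C(F)(F)F | intermediate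
7 | 3-[2,4-bis(trimethylsilyloxy)phenyl]-5-hydroxy-7-methoxy-4H-chromen-4-one | COc1cc(O)c2c(c1)occ(-c1ccc(O[Si](C)(C)C)cc1O[Si](C)(C)C)c2=O | intermediate
8 | cajanin, 3-(2,4-dihydroxyphenyl)-5-hydroxy-7-methoxy-4H-chromen-4-one | COc1cc(O)c2c(c1)occ(-c1ccc(O)cc1O)c2=O | intermediate
9 | 1-(4-hydroxyphenyl)ethan-1-one | CC(=O)c1ccc(O)cc1 | starting material
10 | 2,4-dimethoxybenzaldehyde | COc1ccc(C=O)c(OC)c1 | starting material
11 | (E)-3-(2,4-dimethoxyphenyl)-1-(4-hydroxyphenyl)prop-2-en-1-one | COc1ccc(/C=C/C(=O)c2ccc(O)cc2)c(OC)c1 | intermediate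
12 | (E)-3-(2,4-dimethoxyphenyl)-1-(4-hydroxyphenyl)prop-2-en-1-ol, racemic | COc1ccc(/C=C/C(O)c2ccc(O)cc2)c(OC)c1 | intermediate
13 | 4-[(2E)-3-(2,4-dimethoxyphenyl)prop-2-en-1-ylidene]cyclohexa-2,5-dien-1-one | COc1ccc(/C=C/C=C2C=CC(=O)C=C2)c(OC)c1 | intermediate
14 | caraganin B, 3-{5-[(1R,2E)-3-(2,4-dimethoxyphenyl)-1-(4-hydroxyphenyl)prop-2-en-1-yl]-2,4-dihydroxyphenyl}-5-hydroxy-7-methoxy-4H-chromen-4-one | COc1ccc(/C=C/[C@H](c2ccc(O)cc2)c2cc(-c3coc4cc(OC)cc(O)c4c3=O)c(O)cc2O)c(OC)c1 | target

**Totals**
Total steps: 5. Longest linear sequence: 3 (steps 1, 2, 5 or steps 3, 4, 5).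

**Three steps most likely to fail**

1. Step 2. Risks: loss of H-2 instead of the aryl shift would give the flavone; trifluoroacetate could be transferred to C-3; the ring A phenols could be oxidised by 4. The fallback sets out from 3 and comes back at 8. Iodine (I2, CHCl3, rt) converts 3 into 5-hydroxy-3-iodo-7-methoxy-4H-chromen-4-one F1, the stable α-iodo enone form of the same electrophilic C-3. Suzuki–Miyaura coupling of F1 with commercial 2,4-bis(benzyloxy)phenylboronic acid (Pd(PPh3)4, K2CO3, dioxane/H2O, 80 °C) gives 3-[2,4-bis(benzyloxy)phenyl]-5-hydroxy-7-methoxy-4H-chromen-4-one F2. Hydrogenolysis (H2, palladium on carbon, EtOAc/MeOH, rt) then returns 8.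

2. Step 5. Risks: low enantioselectivity in the polar solvent that 8 needs; attack at the other allyl terminus or on ring A (C-6/C-8); self-condensation of 13. The fallback sets out from 8 and 12 and comes back at 14. The same addition is run with achiral diphenyl hydrogen phosphate (10 mol%), which gives 14 together with its mirror image (S)-caraganin B F3 as the racemate. Preparative chiral SFC (amylose tris(3,5-dimethylphenylcarbamate) phase, CO2/MeOH) removes F3 and delivers 14. This rescues enantiopurity only; it does not correct a regiochemical failure.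

3. Step 4. Risks: the phenoxide-deactivated enone may be reduced sluggishly or at the β-carbon, and 12 ionises easily on handling. The fallback sets out from 10 and comes back at 12. Wittig olefination of 10 with (triphenylphosphoranylidene)acetaldehyde (toluene, 80 °C) gives (E)-3-(2,4-dimethoxyphenyl)prop-2-enal F4. 1,2-Addition of 4-(tert-butyldimethylsilyloxy)phenylmagnesium bromide (THF, −78 °C) gives (E)-1-[4-(tert-butyldimethylsilyloxy)phenyl]-3-(2,4-dimethoxyphenyl)prop-2-en-1-ol F5, which cannot form a quinone methide and can be stored. Bu4NF/AcOH (THF, 0 °C) releases 12 just before step 5.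

**Further compounds**
F1 | step 2 | 5-hydroxy-3-iodo-7-methoxy-4H-chromen-4-one | COc1cc(O)c2c(c1)occ(I)c2=O
F2 | step 2 | 3-[2,4-bis(benzyloxy)phenyl]-5-hydroxy-7-methoxy-4H-chromen-4-one | COc1cc(O)c2c(c1)occ(-c1ccc(OCc3ccccc3)cc1OCc1ccccc1)c2=O
F3 | step 5 | (S)-caraganin B | COc1ccc(/C=C/[C@@H](c2ccc(O)cc2)c2cc(-c3coc4cc(OC)cc(O)c4c3=O)c(O)cc2O)c(OC)c1
F4 | step 4 | (E)-3-(2,4-dimethoxyphenyl)prop-2-enal | COc1ccc(/C=C/C=O)c(OC)c1
F5 | step 4 | (E)-1-[4-(tert-butyldimethylsilyloxy)phenyl]-3-(2,4-dimethoxyphenyl)prop-2-en-1-ol, racemic | COc1ccc(/C=C/C(O)c2ccc(O[Si](C)(C)C(C)(C)C)cc2)c(OC)c1
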